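**Retrosynthetic overview**

1. The strategy rests on the carbocycle's cis-diol, tertiary carbinol C7 (with its methyl) beside secondary carbinol C8, flanked by C8a, C4a, C5 and C6, which are sp2 or reachable from sp2. This is the pattern of an arene cis-dihydrodiol, so the carbocycle is the ring of benzoic acid, C7/C8 come from enzymatic ipso,ortho-dihydroxylation, and the carboxyl carbon becomes the C7 methyl.
2. The diene is elaborated by singlet oxygen/Kornblum–DeLaMare (C8a ketone, C6 carbinol), iodination at C4a, C8a methylenation/hydroboration (C1 and the C8a stereocentre) and C6 oxidation, giving β-iodoenone 16.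
3. Late disconnections: C5–Cl (electrophilic chlorination, last), O2–C3 (6-endo addition of the C1 hydroxyl to an ynenone) and C4a–C4 (Sonogashira coupling of 16 with enyne 31).
4. Enyne 31: C2′/C3′ by Brown crotylboration of methacrolein, oxolane by hydroboration/cycloetherification, C11 by chelation-controlled ethynylation of a methyl ketone, then E-vinyl iodide and coupling with trimethylsilylacetylene.
5. Ring order: carbocycle (the arene ring, dearomatised in step 1), oxolane (step 16, side branch), pyran (step 23).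

Key step: step 1

Remark (assumption): target locants (O2, C1, C3–C8a, C9–C11, O1′–C5′) are used for every intermediate, "upper face" means the face of the C7 methyl group, and the two reducing equivalents of step 1 are taken to come from cellular NADH regenerated on the co-substrate fructose.

**Route**

Step 1
Reactants: 1 benzoic acid
Product: 2 (1S,2R)-1,2-dihydroxycyclohexa-3,5-diene-1-carboxylic acid
Conditions: whole cells of Cupriavidus necator B9 (benzoate 1,2-dioxygenase active, cis-diol dehydrogenase inactive), mineral salts medium with fructose, sodium benzoate fed-batch, air, pH 7, 30 °C; cell removal, pH 3 at 0 °C, EtOAc extraction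
Reagents that add atoms: dioxygen, O=O
Why: Benzoate 1,2-dioxygenase, a non-heme iron dioxygenase supplied with electrons from NADH, binds benzoate through its carboxylate and transfers both atoms of one O2 molecule suprafacially to the ipso and ortho carbons, so the C7–O and C8–O bonds form on one face and the C8a=C4a–C5=C6 diene remains. The closest known reaction type is microbial arene cis-dihydroxylation, here in the ipso,ortho mode established for benzoic acid itself. No ring closes; the carbocycle of the target is the benzene ring of 1. Both new stereocentres (C7 and C8, 1S,2R in 2) are set by the chiral active site, which presents a single arene face to the iron-bound oxygen. The step needs ipso,ortho rather than ortho,meta regioselectivity and one enantioface; both come from carboxylate recognition in the enzyme pocket, and the missing dehydrogenase lets 2 accumulate instead of being rearomatised to catechol.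

Step 2
Reactants: 2 (1S,2R)-1,2-dihydroxycyclohexa-3,5-diene-1-carboxylic acid
Product: 3 (3aS,7aR)-2,2-dimethyl-3a,7a-dihydro-1,3-benzodioxole-3a-carboxylic acid
Conditions: 2,2-dimethoxypropane, TsOH·H2O (cat.), acetone, 0 °C → rt
Reagents that add atoms: 2,2-dimethoxypropane, COC(C)(C)OC
Why: Acid-catalysed transketalisation closes the dioxolane on the cis-diol, the standard protection of arene cis-dihydrodiols, and is run cold and briefly so that dehydrative rearomatisation does not compete.

Step 3
Reactants: 3 (3aS,7aR)-2,2-dimethyl-3a,7a-dihydro-1,3-benzodioxole-3a-carboxylic acid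
Product: 4 [(3aR,7aR)-2,2-dimethyl-3a,7a-dihydro-1,3-benzodioxol-3a-yl]methanol
Conditions: LiAlH4, THF, 0 °C → rt; then H2O, aq NaOH
Reagents that add atoms: none
Why: LiAlH4 reduces the carboxylic acid through its carboxylate to the primary alcohol, while the non-conjugated diene and the ketal are inert to hydride.

Step 4
Reactants: 4 [(3aR,7aR)-2,2-dimethyl-3a,7a-dihydro-1,3-benzodioxol-3a-yl]methanol
Product: 5 [(3aR,7aR)-2,2-dimethyl-3a,7a-dihydro-1,3-benzodioxol-3a-yl]methyl 4-methylbenzenesulfonate
Conditions: TsCl, Et3N, DMAP (cat.), CH2Cl2, 0 °C → rt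
Reagents that add atoms: 4-methylbenzenesulfonyl chloride, Cc1ccc(cc1)S(Cl)(=O)=O
Why: Sulfonylation of the only free hydroxyl group, a primary neopentyl-type alcohol, gives the leaving group for deoxygenation.

Step 5
Reactants: 5 [(3aR,7aR)-2,2-dimethyl-3a,7a-dihydro-1,3-benzodioxol-3a-yl]methyl 4-methylbenzenesulfonate
Product: 6 (3aS,7aR)-2,2,3a-trimethyl-3a,7a-dihydro-1,3-benzodioxole
Conditions: LiEt3BH (3 equiv), THF, 0 → 45 °C; then H2O
Reagents that add atoms: none
Why: SN2 displacement of the sulfonate by the strongly nucleophilic hydride LiEt3BH, the usual reagent for hindered primary sulfonates, turns the former carboxyl carbon into the C7 methyl group, and with no β-hydrogen elimination cannot compete.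

Step 6
Reactants: 6 (3aS,7aR)-2,2,3a-trimethyl-3a,7a-dihydro-1,3-benzodioxole
Product: 8 hydroxy enone (C8a ketone; C4a=C5; C6–OH on the upper face; 7,8-O-isopropylidene), via endoperoxide 7 (not isolated)
Conditions: O2, tetraphenylporphyrin (cat.), visible light, CH2Cl2, −40 °C; then Et3N, 0 °C
Reagents that add atoms: dioxygen, O=O
Why: [4+2] cycloaddition of singlet oxygen across C6 and C8a on the diene face anti to the dioxolane gives 7, and Kornblum–DeLaMare rearrangement with Et3N removes the less hindered bridgehead hydrogen H8a (H6 is flanked by the quaternary C7) to give the C8a ketone and the C6 carbinol, whose configuration is erased later by oxidation.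

Step 7
Reactants: 8 hydroxy enone
Product: 9 tert-butyldimethylsilyl ether of 8 (C6–OTBS)
Conditions: TBSOTf, 2,6-lutidine, CH2Cl2, −78 → 0 °C
Reagents that add atoms: tert-butyldimethylsilyl trifluoromethanesulfonate, CC(C)(C)[Si](C)(C)OS(=O)(=O)C(F)(F)F
Why: Silylation of the hindered secondary allylic alcohol with the silyl triflate at low temperature, using a weak hindered base that does not enolise the α-alkoxy ketone.

Step 8
Reactants: 9 silyl ether enone
Product: 10 α-iodo enone (iodine at C4a; C8a ketone; C6–OTBS; 7,8-O-isopropylidene)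
Conditions: I2, pyridine/CH2Cl2 (1:1), 0 °C → rt
Reagents that add atoms: iodine, II
Why: α-Iodination of the enone by the pyridine–iodine addition–elimination sequence (conjugate addition of pyridine at C5, iodination of the enolate at C4a, loss of pyridine) places iodine on the α-carbon C4a.

Step 9
Reactants: 10 α-iodo enone
Product: 11 iodo diene (C8a=CH2; C4a–I; C4a=C5; C6–OTBS; 7,8-O-isopropylidene)
Conditions: Cp2Ti(μ-Cl)(μ-CH2)AlMe2, pyridine (cat.), THF/toluene, −40 → 0 °C
Reagents that add atoms: Tebbe reagent Cp2Ti(μ-Cl)(μ-CH2)AlMe2, C[Al-]1(C)C[Ti]([Cl+]1)(C1C=CC=C1)C1C=CC=C1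
Why: Tebbe methylenation ([2+2] addition of the titanium methylidene to the carbonyl and cycloreversion) converts the C8a ketone into the exocyclic methylene without base, avoiding enolisation toward C8 and β-elimination of the ketal oxygen.

Step 10
Reactants: 11 iodo diene
Product: 13 primary alcohol (C1–OH cis to O8; 8aS; C4a–I; C6–OTBS; 7,8-O-isopropylidene), via B-alkyl-9-borabicyclononane 12 (not isolated)
Conditions: 9-BBN (0.5 M in THF, 3 equiv), THF, 0 °C → rt; then 3 M NaOH, 30% H2O2, 0 °C
Reagents that add atoms: 9-borabicyclo[3.3.1]nonane, B1C2CCCC1CCC2 (boron carried by 12 only); hydrogen peroxide, OO (oxygen on C1)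
Why: In this hydroboration–oxidation 9-BBN puts boron on the terminal carbon C1 of the 1,1-disubstituted alkene (the iodo-substituted ring alkene is inert) and should deliver hydrogen to C8a on the face anti to the cis-fused dioxolane, as is usual for exocyclic methylenes beside an allylic C–O bond, so that C1 ends cis to O8 (8aS), and the C–B bond is oxidised with retention.

Step 11
Reactants: 13 primary alcohol
Product: 14 diol (C1–OH and C6–OH; C4a–I; 7,8-O-isopropylidene)
Conditions: Bu4NF, THF, 0 °C → rt
Reagents that add atoms: none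
Why: Fluoride-induced desilylation frees the C6 carbinol at a stage without any carbonyl group, so the basic fluoride is harmless.

Step 12
Reactants: 14 diol
Product: 15 β-iodoenone (C6 ketone; C5=C4a–I; C1–OH; 7,8-O-isopropylidene)
Conditions: activated MnO2 (excess), CH2Cl2, rt
Reagents that add atoms: none
Why: MnO2 oxidises only the allylic secondary alcohol at C6 and leaves the non-allylic primary C1 hydroxyl untouched, giving the β-iodoenone.

Step 13
Reactants: 15 β-iodoenone
Product: 16 (4S,5R,6R)-5,6-dihydroxy-4-(hydroxymethyl)-3-iodo-6-methylcyclohex-2-en-1-one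
Conditions: CF3CO2H/H2O (4:1), 0 °C → rt
Reagents that add atoms: none
Why: Acid-catalysed ketal hydrolysis releases the 7,8-diol while the molecule still carries no acid-labile side chain, and aqueous trifluoroacetic acid avoids halide exchange at the β-iodoenone.

Step 14
Reactants: 17 methacrolein
Product: 19 (3S,4S)-2,4-dimethylhexa-1,5-dien-3-ol, via diisopinocampheylborinate 18 (not isolated)
Conditions: trans-2-butene, n-BuLi, KOt-Bu, THF, −78 → −45 °C; (−)-Ipc2BOMe, −78 °C; BF3·OEt2; 17, −78 °C; then 3 M NaOH, 30% H2O2, rt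
Reagents that add atoms: trans-2-butene, C/C=C/C; (−)-B-methoxydiisopinocampheylborane, COB([C@@H]1C[C@@H]2C[C@H]([C@H]1C)C2(C)C)[C@@H]1C[C@@H]2C[C@H]([C@H]1C)C2(C)C (boron and isopinocampheyl groups carried by 18 only)
Why: In this Brown (E)-crotylboration the chair Zimmerman–Traxler transition state translates the E-geometry into the anti relationship, and the isopinocampheyl groups derived from (+)-α-pinene direct attack to the Si face of the aldehyde, which sets C2′ and C3′ as the 3S,4S adduct.

Step 15
Reactants: 19 (3S,4S)-2,4-dimethylhexa-1,5-dien-3-ol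
Product: 21 (3S,4S)-3,5-dimethylhex-5-ene-1,4-diol, via bis(disiamylboryl) intermediate 20 (not isolated)
Conditions: Sia2BH (from BH3·THF and 2-methylbut-2-ene), THF, −10 → 0 °C; then 3 M NaOH, 30% H2O2, 0 °C → rt
Reagents that add atoms: disiamylborane, CC(C)C(C)BC(C)C(C)C (boron carried by 20 only); hydrogen peroxide, OO (oxygen on C5′)
Why: Chemoselective hydroboration–oxidation, in which the bulky dialkylborane reacts with the monosubstituted vinyl group much faster than with the 1,1-disubstituted, oxygen-deactivated isopropenyl group and places boron on the terminal carbon.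

Step 16
Reactants: 21 (3S,4S)-3,5-dimethylhex-5-ene-1,4-diol
Product: 23 (2S,3S)-3-methyl-2-(prop-1-en-2-yl)oxolane, via primary monosulfonate 22 (not isolated)
Conditions: TsCl (1.05 equiv), pyridine, CH2Cl2, 0 °C → rt; then 40 °C
Reagents that add atoms: 4-methylbenzenesulfonyl chloride, Cc1ccc(cc1)S(Cl)(=O)=O (carried by 22 only)
Why: Selective sulfonylation of the primary hydroxyl and 5-exo-tet Williamson cyclisation by the secondary hydroxyl close the oxolane without touching a stereocentre, so the trans 2,3-relationship follows from step 14.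

Step 17
Reactants: 23 (2S,3S)-3-methyl-2-(prop-1-en-2-yl)oxolane
Product: 25 1-[(2S,3S)-3-methyloxolan-2-yl]ethan-1-one, via ozonide 24 (not isolated)
Conditions: O3, CH2Cl2, −78 °C; then PPh3, −78 °C → rt
Reagents that add atoms: ozone, [O-][O+]=O
Why: Ozonolysis of the isopropenyl group (1,3-dipolar cycloaddition, cycloreversion, recombination to ozonide 24) and reduction with PPh3 give the methyl ketone under neutral conditions that do not epimerise C2′.

Step 18
Reactants: 25 1-[(2S,3S)-3-methyloxolan-2-yl]ethan-1-one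
Product: 26 (2S)-2-[(2S,3S)-3-methyloxolan-2-yl]but-3-yn-2-ol
Conditions: HC≡CMgBr (0.5 M in THF), THF, −78 → −20 °C; then H2O
Reagents that add atoms: ethynylmagnesium bromide, C#C[Mg]Br
Why: Chelation-controlled Grignard addition (Cram chelate model), in which magnesium bridges the ketone oxygen and the ring oxygen O1′ and the acetylide attacks from the side of the C2′ hydrogen, opposite ring carbon C3′, setting C11 as S.

Step 19
Reactants: 26 (2S)-2-[(2S,3S)-3-methyloxolan-2-yl]but-3-yn-2-ol
Product: 28 (2S,3E)-4-iodo-2-[(2S,3S)-3-methyloxolan-2-yl]but-3-en-2-ol, via E-vinylstannane 27 (not isolated)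
Conditions: Bu3SnH, Pd(PPh3)2Cl2 (2 mol %), THF, 0 °C; then I2, CH2Cl2, 0 °C
Reagents that add atoms: tributyltin hydride, CCCC[SnH](CCCC)CCCC (tin carried by 27 only); iodine, II
Why: Palladium-catalysed syn-hydrostannation places tin on the terminal carbon of the hindered tertiary propargylic alcohol to give the E-vinylstannane, and iododestannylation retains the alkene geometry.

Step 20
Reactants: 28 (2S,3E)-4-iodo-2-[(2S,3S)-3-methyloxolan-2-yl]but-3-en-2-ol; 29 trimethylsilylacetylene
Product: 30 (2S,3E)-2-[(2S,3S)-3-methyloxolan-2-yl]-6-(trimethylsilyl)hex-3-en-5-yn-2-ol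
Conditions: Pd(PPh3)2Cl2 (3 mol %), CuI (6 mol %), Et3N, THF, rt
Reagents that add atoms: none
Why: Sonogashira coupling of the E-alkenyl iodide with the terminal alkyne proceeds with retention of alkene geometry and tolerates the free tertiary alcohol.

Step 21
Reactants: 30 silylated enyne
Product: 31 (2S,3E)-2-[(2S,3S)-3-methyloxolan-2-yl]hex-3-en-5-yn-2-ol
Conditions: K2CO3, MeOH, rt
Reagents that add atoms: none
Why: Base-mediated methanolysis of the alkynyl C–Si bond frees the terminal alkyne.

Step 22
Reactants: 16 (4S,5R,6R)-5,6-dihydroxy-4-(hydroxymethyl)-3-iodo-6-methylcyclohex-2-en-1-one; 31 enyne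
Product: 32 (4S,5R,6R)-5,6-dihydroxy-4-(hydroxymethyl)-3-{(3E,5S)-5-hydroxy-5-[(2S,3S)-3-methyloxolan-2-yl]hex-3-en-1-yn-1-yl}-6-methylcyclohex-2-en-1-one
Conditions: Pd(PPh3)2Cl2 (5 mol %), CuI (10 mol %), i-Pr2NH, THF (degassed), 0 °C → rt
Reagents that add atoms: none
Why: Sonogashira coupling, in which the β-iodoenone adds rapidly to zerovalent palladium at or below room temperature and the copper acetylide of 31 forms the C4a–C4 bond without interference from the free hydroxyl groups.

Step 23
Reactants: 32 ynenone tetraol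
Product: 33 (7R,8R,8aS)-7,8-dihydroxy-3-{(1E,3S)-3-hydroxy-3-[(2S,3S)-3-methyloxolan-2-yl]but-1-en-1-yl}-7-methyl-1,7,8,8a-tetrahydro-6H-isochromen-6-one
Conditions: Ph3PAuNTf2 (2 mol %), THF, 0 °C → rt
Reagents that add atoms: none
Why: Monovalent-gold-catalysed 6-endo-dig hydroalkoxylation (alkynol cycloisomerisation, as for 2-alkynylbenzyl alcohols to 1H-isochromenes) adds the C1 hydroxyl to C3, the δ-carbon of the ynenone, so the conjugate polarisation favours 6-endo over 5-exo closure, protodeauration at C4 gives the dienol ether, and the E-alkene keeps the C11 hydroxyl away from the alkyne.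

Step 24
Reactants: 33 deschloro bicycle
Product: 34 (7R,8R,8aS)-5-chloro-7,8-dihydroxy-3-{(1E,3S)-3-hydroxy-3-[(2S,3S)-3-methyloxolan-2-yl]but-1-en-1-yl}-7-methyl-1,7,8,8a-tetrahydro-6H-isochromen-6-one (CNP0432723.3)
Conditions: N-chlorosuccinimide (1.05 equiv), MeCN, 0 °C → rt, dark
Reagents that add atoms: N-chlorosuccinimide, O=C1CCC(=O)N1Cl
Why: Electrophilic chlorination of the push–pull dienol ether O2–C3=C4–C4a=C5–C6=O at its terminus C5, the α-carbon of the vinylogous ester, followed by loss of H5, as in the chlorination of azaphilone cores with N-chlorosuccinimide.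

**Compound list**

1 | benzoic acid | OC(=O)c1ccccc1 | starting material
2 | (1S,2R)-1,2-dihydroxycyclohexa-3,5-diene-1-carboxylic acid | C1=C[C@](C(=O)O)(O)[C@H](O)C=C1 | intermediate
3 | (3aS,7aR)-2,2-dimethyl-3a,7a-dihydro-1,3-benzodioxole-3a-carboxylic acid | C1=C[C@]2(C(=O)O)OC(C)(C)O[C@@H]2C=C1 | intermediate
4 | [(3aR,7aR)-2,2-dimethyl-3a,7a-dihydro-1,3-benzodioxol-3a-yl]methanol | C1=C[C@]2(CO)OC(C)(C)O[C@@H]2C=C1 | intermediate
5 | [(3aR,7aR)-2,2-dimethyl-3a,7a-dihydro-1,3-benzodioxol-3a-yl]methyl 4-methylbenzenesulfonate | C1=C[C@]2(COS(=O)(=O)c3ccc(C)cc3)OC(C)(C)O[C@@H]2C=C1 | intermediate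
6 | (3aS,7aR)-2,2,3a-trimethyl-3a,7a-dihydro-1,3-benzodioxole | C1=C[C@]2(C)OC(C)(C)O[C@@H]2C=C1 | intermediate
7 | endoperoxide: O–O bridge across C6 and C8a on the upper face, anti to the dioxolane (not isolated) | [C@H]12C=C[C@H](OO1)[C@H]3OC(C)(C)O[C@@]23C | intermediate
8 | (3aS,7R,7aS)-7-hydroxy-2,2,7a-trimethyl-7,7a-dihydro-1,3-benzodioxol-4(3aH)-one (C8a ketone, C4a=C5, C6–OH on the upper face) | O[C@@H]1C=CC(=O)[C@H]2OC(C)(C)O[C@@]12C | intermediate
9 | tert-butyldimethylsilyl ether of 8 (C6–OTBS) | CC(C)(C)[Si](C)(C)O[C@@H]1C=CC(=O)[C@H]2OC(C)(C)O[C@@]12C | intermediate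
10 | α-iodo enone: 9 with iodine at C4a | CC(C)(C)[Si](C)(C)O[C@@H]1C=C(I)C(=O)[C@H]2OC(C)(C)O[C@@]12C | intermediate
11 | iodo diene: C8a=CH2, C4a–I, C4a=C5, C6–OTBS, 7,8-O-isopropylidene | CC(C)(C)[Si](C)(C)O[C@@H]1C=C(I)C(=C)[C@H]2OC(C)(C)O[C@@]12C | intermediate
12 | B-alkyl-9-borabicyclo[3.3.1]nonane: boron on C1, 8aS (not isolated) | CC(C)(C)[Si](C)(C)O[C@@H]1C=C(I)[C@@H](CB3C4CCCC3CCC4)[C@H]2OC(C)(C)O[C@@]12C | intermediate
13 | primary alcohol: C1–OH cis to O8 (8aS), C4a–I, C6–OTBS, 7,8-O-isopropylidene | CC(C)(C)[Si](C)(C)O[C@@H]1C=C(I)[C@@H](CO)[C@H]2OC(C)(C)O[C@@]12C | intermediate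
14 | diol: C1–OH and C6–OH, C4a–I, 7,8-O-isopropylidene | O[C@@H]1C=C(I)[C@@H](CO)[C@H]2OC(C)(C)O[C@@]12C | intermediate
15 | β-iodoenone: C6 ketone, C5=C4a–I, C1–OH, 7,8-O-isopropylidene | O=C1C=C(I)[C@@H](CO)[C@H]2OC(C)(C)O[C@@]12C | intermediate
16 | (4S,5R,6R)-5,6-dihydroxy-4-(hydroxymethyl)-3-iodo-6-methylcyclohex-2-en-1-one | IC1=CC(=O)[C@](C)(O)[C@H](O)[C@@H]1CO | intermediate
17 | methacrolein (2-methylprop-2-enal) | CC(=C)C=O | starting material
18 | diisopinocampheylborinate of 19 (not isolated) | C[C@@H](C=C)[C@H](OB([C@@H]1C[C@@H]2C[C@H]([C@H]1C)C2(C)C)[C@@H]1C[C@@H]2C[C@H]([C@H]1C)C2(C)C)C(C)=C | intermediate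
19 | (3S,4S)-2,4-dimethylhexa-1,5-dien-3-ol | C[C@@H](C=C)[C@H](O)C(C)=C | intermediate
20 | O,C-bis(disiamylboryl) intermediate: boron on O and on C5′ (not isolated) | C[C@@H](CCB(C(C)C(C)C)C(C)C(C)C)[C@H](OB(C(C)C(C)C)C(C)C(C)C)C(C)=C | intermediate
21 | (3S,4S)-3,5-dimethylhex-5-ene-1,4-diol | C[C@@H](CCO)[C@H](O)C(C)=C | intermediate
22 | primary 4-methylbenzenesulfonate of 21 (not isolated) | C[C@@H](CCOS(=O)(=O)c1ccc(C)cc1)[C@H](O)C(C)=C | intermediate
23 | (2S,3S)-3-methyl-2-(prop-1-en-2-yl)oxolane | C[C@H]1CCO[C@@H]1C(C)=C | intermediate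
24 | 3-methyl-3-[(2S,3S)-3-methyloxolan-2-yl]-1,2,4-trioxolane, mixture at the trioxolane carbon (not isolated) | C[C@H]1CCO[C@@H]1C1(C)OCOO1 | intermediate
25 | 1-[(2S,3S)-3-methyloxolan-2-yl]ethan-1-one | C[C@H]1CCO[C@@H]1C(C)=O | intermediate
26 | (2S)-2-[(2S,3S)-3-methyloxolan-2-yl]but-3-yn-2-ol | C[C@H]1CCO[C@@H]1[C@@](C)(O)C#C | intermediate
27 | (2S,3E)-2-[(2S,3S)-3-methyloxolan-2-yl]-4-(tributylstannyl)but-3-en-2-ol (not isolated) | C[C@H]1CCO[C@@H]1[C@@](C)(O)/C=C/[Sn](CCCC)(CCCC)CCCC | intermediate
28 | (2S,3E)-4-iodo-2-[(2S,3S)-3-methyloxolan-2-yl]but-3-en-2-ol | C[C@H]1CCO[C@@H]1[C@@](C)(O)/C=C/I | intermediate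
29 | trimethylsilylacetylene | C#C[Si](C)(C)C | starting material
30 | (2S,3E)-2-[(2S,3S)-3-methyloxolan-2-yl]-6-(trimethylsilyl)hex-3-en-5-yn-2-ol | C[C@H]1CCO[C@@H]1[C@@](C)(O)/C=C/C#C[Si](C)(C)C | intermediate
31 | (2S,3E)-2-[(2S,3S)-3-methyloxolan-2-yl]hex-3-en-5-yn-2-ol | C[C@H]1CCO[C@@H]1[C@@](C)(O)/C=C/C#C | intermediate
32 | (4S,5R,6R)-5,6-dihydroxy-4-(hydroxymethyl)-3-{(3E,5S)-5-hydroxy-5-[(2S,3S)-3-methyloxolan-2-yl]hex-3-en-1-yn-1-yl}-6-methylcyclohex-2-en-1-one | C[C@H]1CCO[C@@H]1[C@@](C)(O)/C=C/C#CC2=CC(=O)[C@](C)(O)[C@H](O)[C@@H]2CO | intermediate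
33 | (7R,8R,8aS)-7,8-dihydroxy-3-{(1E,3S)-3-hydroxy-3-[(2S,3S)-3-methyloxolan-2-yl]but-1-en-1-yl}-7-methyl-1,7,8,8a-tetrahydro-6H-isochromen-6-one | C[C@H]1CCO[C@@H]1[C@@](C)(O)/C=C/C1=CC2=CC(=O)[C@](C)(O)[C@H](O)[C@@H]2CO1 | intermediate
34 | (7R,8R,8aS)-5-chloro-7,8-dihydroxy-3-{(1E,3S)-3-hydroxy-3-[(2S,3S)-3-methyloxolan-2-yl]but-1-en-1-yl}-7-methyl-1,7,8,8a-tetrahydro-6H-isochromen-6-one (CNP0432723.3) | C[C@H]1CCO[C@@H]1[C@@](C)(O)/C=C/C1=CC2=C(Cl)C(=O)[C@](C)(O)[C@H](O)[C@@H]2CO1 | target

**Step count**

Total: 24 steps. Longest linear sequence: 16 steps (steps 1–13 and 22–24, from benzoic acid); the side chain is 8 steps (14–21) before the coupling.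

**Steps most likely to fail**

Step 10. What may go wrong is poor facial selectivity in the hydroboration: if hydrogen is delivered to C8a on the dioxolane face, the C8a epimer forms, and it cannot be corrected later.

Step 6. What may go wrong is loss of regiocontrol in the base-induced opening of the endoperoxide: removal of H6 instead of H8a would give the transposed hydroxy enone (C6 ketone, C8a carbinol). The fallback separates O–O cleavage from oxidation and sets out from 7. Thiourea reduces the peroxide bond to the cis-ene-1,4-diol F1, and MnO2 then oxidises the less hindered allylic carbinol at C8a (flanked by a CH) in preference to the neopentyl-type C6 carbinol, which returns 8.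

Step 5. What may go wrong is a slow displacement at the neopentyl-type carbon, with hydride attacking sulfur (returning 4) and the diene dimerising thermally in the meantime. The fallback opens a strained epoxide instead of displacing a sulfonate and sets out from 2. LiAlH4 reduces the unprotected acid to (1R,2R)-1-(hydroxymethyl)cyclohexa-3,5-diene-1,2-diol F2. TsCl in pyridine at −20 °C sulfonylates the primary hydroxyl selectively to give the primary sulfonate F3. K2CO3 in MeOH closes (3R,4R)-1-oxaspiro[2.5]octa-5,7-dien-4-ol F4 through the tertiary alkoxide. LiEt3BH opens the epoxide at its CH2 terminus to give (1S,2R)-1-methylcyclohexa-3,5-diene-1,2-diol F5, and 2,2-dimethoxypropane with catalytic TsOH gives 6.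

**Further compounds**

F1 | step 6 | cis-ene-1,4-diol (C6–OH and C8a–OH on the upper face; 7,8-O-isopropylidene) | O[C@@H]1C=C[C@H](O)[C@H]2OC(C)(C)O[C@@]12C
F2 | step 5 | (1R,2R)-1-(hydroxymethyl)cyclohexa-3,5-diene-1,2-diol | C1=C[C@](CO)(O)[C@H](O)C=C1
F3 | step 5 | primary 4-methylbenzenesulfonate of F2 | C1=C[C@](COS(=O)(=O)c2ccc(C)cc2)(O)[C@H](O)C=C1
F4 | step 5 | (3R,4R)-1-oxaspiro[2.5]octa-5,7-dien-4-ol | C1=C[C@@]2(CO2)[C@H](O)C=C1
F5 | step 5 | (1S,2R)-1-methylcyclohexa-3,5-diene-1,2-diol | C1=C[C@](C)(O)[C@H](O)C=C1
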